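**Plan**
- Cuts: first the depside ester bond between the ring B carbonyl carbon and O-4 of ring A. Then the C1–CO2H bond of ring A, back to 5-heptylresorcinol. Last the C3'–C4' and C5'–C6' bonds of ring B.
- Enabling feature: in ring B the run C6'(pentyl)–C1'(carbonyl)–C2'(OMe)–C3'(H) is the C6–C5–C4–C3 diene of a 4-methoxy-6-pentyl-2-pyrone-5-carboxylate. C4'(OMe)–C5'(H) are the two carbons of 1,1-dimethoxyethene, which take the place of the O1–C2 lactone unit.
- Forward: the pyrone ring is closed from C-acylated dimethyl 3-oxoglutarate and turned into ring B by cycloaddition with loss of CO2 and methanol. Ring A is bought as the arene and carboxylated.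
- Joining: the two halves are esterified at O-4, O-2 is then methylated, and the benzyl ester is removed last.
- Stereochemistry: the target has no stereocentre and no stereogenic double bond. Only regiochemistry needs control (cycloaddition, carboxylation, O-4 over O-2).

Key step: step 4

Remark: the acylated oxoglutarate is drawn as its tricarbonyl tautomer (its methine centre is labile through enolisation) and the bridged cycloadduct forms as a racemate, so no SMILES of this route carries a stereodescriptor.

Step 1
Reactants: 1 dimethyl 3-oxoglutarate; 2 hexanoyl chloride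
Product: 3 dimethyl 2-hexanoyl-3-oxopentanedioate
Conditions: MgCl2 (1 equiv), pyridine (2 equiv), CH2Cl2, 0 °C; then 2 (1 equiv), 0 °C to rt; cold aq. HCl work-up
Reagents that add atoms: none
Why: Soft enolisation gives the magnesium chelate of the β-keto ester, which is acylated on carbon rather than on oxygen (C-acylation of a magnesium enolate with an acid chloride), and the more acidic tricarbonyl product stays chelated, which should hold back a second acylation.

Step 2
Reactants: 3 dimethyl 2-hexanoyl-3-oxopentanedioate
Product: 4 methyl 4-hydroxy-2-oxo-6-pentyl-2H-pyran-5-carboxylate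
Conditions: conc. H2SO4, 0 °C to rt; poured onto ice
Reagents that add atoms: none
Why: In an acid-promoted enol lactonisation (6-exo-trig) the enol oxygen of the hexanoyl carbonyl attacks the remote ester with loss of methanol, which is the usual closure of 2-acyl-3-oxoglutarates to 4-hydroxy-2-pyrone-5-carboxylates and the only six-membered lactone open to 3.

Step 3
Reactants: 4 methyl 4-hydroxy-2-oxo-6-pentyl-2H-pyran-5-carboxylate
Product: 5 methyl 4-methoxy-2-oxo-6-pentyl-2H-pyran-5-carboxylate
Conditions: Me2SO4 (1.1 equiv), K2CO3, acetone, reflux
Reagents that add atoms: dimethyl sulfate, COS(=O)(=O)OC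
Why: This is a Williamson-type O-alkylation of the vinylogous acid, and with a hard methylating agent and K2CO3 in acetone 4-hydroxy-2-pyrones are known to be methylated on O-4 to the 4-methoxy-2-pyrone rather than on the lactone carbonyl oxygen.

Step 4
Reactants: 5 methyl 4-methoxy-2-oxo-6-pentyl-2H-pyran-5-carboxylate; 6 1,1-dimethoxyethene
Product: 9 methyl 2,4-dimethoxy-6-pentylbenzoate, via bridged lactone 7 (not isolated), via ketal cyclohexadiene 8 (not isolated)
Conditions: 6 (6 equiv, added in portions), toluene, sealed base-washed tube, 150 °C
Reagents that add atoms: none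
Why: This is an inverse-electron-demand Diels–Alder reaction of an electron-poor 2-pyrone with a ketene acetal, the reaction type by which 2-pyrone-5-carboxylates are known to give 4-alkoxybenzoates. The nucleophilic CH2 of 6 bonds to C6 of 5 (β-carbon of the C5=C6 enoate and far end of the dienyl lactone) and the dimethoxy-bearing carbon bonds to C3, in one asynchronous event or by way of a dienolate/dialkoxycarbenium zwitterion, so that the new six-membered carbocycle C3–C4–C5–C6–CH2–C(OMe)2 is closed by an intermolecular (4+2) cycloaddition inside bridged lactone 7. Retro-(4+2) loss of CO2 from 7 gives diene 8, and 1,2-elimination of methanol across its ketal carbon and the neighbouring CH2 gives arene 9; both losses are irreversible and should pull a slow, possibly reversible addition forward. The two bridgehead stereocentres of 7 form as a racemate and vanish again in 8, so nothing has to control them and 9 is achiral. The selectivity needed is regiochemical, CH2 to C6 and acetal carbon to C3, and it is secured by the 5-ester and the ring oxygen, which make C6 the most electrophilic diene terminus, and backed by the 4-methoxy group, which makes C3 the nucleophilic end of the dienolate and lowers the electrophilicity of C4. Because the 4-methoxy and 6-pentyl groups slow the addition, an excess of 6 is heated with 5 in a closed, base-washed vessel that keeps the volatile, acid-sensitive dienophile in solution.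

Step 5
Reactants: 9 methyl 2,4-dimethoxy-6-pentylbenzoate
Product: 10 2,4-dimethoxy-6-pentylbenzoic acid
Conditions: KOH, DMSO–H2O, 100 °C; then cold aq. HCl to pH 2
Reagents that add atoms: potassium hydroxide, [K+].[OH-]
Why: Saponification of a benzoate with two ortho substituents needs the weakly solvated hydroxide of hot aqueous DMSO, the customary conditions for 2,4-dialkoxy-6-alkylbenzoates, and cold acidification should spare the electron-rich acid from decarboxylation.

Step 6
Reactants: 11 5-heptylresorcinol
Product: 12 2,4-dihydroxy-6-heptylbenzoic acid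
Conditions: MeOMgOCO2Me (2 M in DMF, excess), 120 °C; then cold aq. HCl
Reagents that add atoms: methoxymagnesium methyl carbonate MeOMgOCO2Me, C[O-].[Mg+2].[O-]C(=O)OC
Why: In this Kolbe–Schmitt-type carboxylation the magnesium phenoxide delivers CO2 to a ring carbon ortho to one hydroxyl and para to the other, the chelated magnesium salicylate draws the equilibrium to the product side, and the method is precedented for turning 5-alkylresorcinols into 6-alkyl-2,4-dihydroxybenzoic acids.

Step 7
Reactants: 12 2,4-dihydroxy-6-heptylbenzoic acid
Product: 13 benzyl 2,4-dihydroxy-6-heptylbenzoate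
Conditions: BnBr (1.05 equiv), KHCO3, DMF, rt
Reagents that add atoms: benzyl bromide, BrCc1ccccc1
Why: This is an SN2 alkylation of the carboxylate, in which KHCO3 is basic enough for the carboxylic acid only, so both phenols should stay free.

Step 8
Reactants: 10 2,4-dimethoxy-6-pentylbenzoic acid; 13 benzyl 2,4-dihydroxy-6-heptylbenzoate
Product: 15 benzyl 4-[(2,4-dimethoxy-6-pentylbenzoyl)oxy]-6-heptyl-2-hydroxybenzoate, via mixed trifluoroacetic anhydride 14 (not isolated)
Conditions: (CF3CO)2O (1.5 equiv), toluene, rt
Reagents that add atoms: none
Why: This is the classical depside esterification through a mixed trifluoroacetic anhydride, whose electron-rich, hindered aroyl group is transferred as an acylium-like species to O-4 because the 2-hydroxyl is hydrogen-bonded to the benzyl ester carbonyl and much less nucleophilic.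

Step 9
Reactants: 15 benzyl 4-[(2,4-dimethoxy-6-pentylbenzoyl)oxy]-6-heptyl-2-hydroxybenzoate
Product: 16 benzyl 4-[(2,4-dimethoxy-6-pentylbenzoyl)oxy]-6-heptyl-2-methoxybenzoate
Conditions: MeI (3 equiv), K2CO3 (anhydrous), DMF, rt to 40 °C
Reagents that add atoms: iodomethane, CI
Why: This is a Williamson O-methylation of the one remaining phenol, in which K2CO3 in DMF breaks the hydrogen bond to the ester while the depside carbonyl is shielded by its ortho methoxy and pentyl groups against attack by phenoxide or carbonate.

Step 10
Reactants: 16 benzyl 4-[(2,4-dimethoxy-6-pentylbenzoyl)oxy]-6-heptyl-2-methoxybenzoate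
Product: 17 4-[(2,4-dimethoxy-6-pentylbenzoyl)oxy]-6-heptyl-2-methoxybenzoic acid (CNP0206304.0)
Conditions: H2 (1 atm), 10% Pd/C, EtOAc, rt
Reagents that add atoms: none
Why: Catalytic hydrogenolysis cleaves the benzylic C–O bond of the benzyl ester under neutral conditions, so the aryl ester, the three methyl ethers and the free acid should be left untouched.

**Compound list**
1 | dimethyl 3-oxoglutarate | COC(=O)CC(=O)CC(=O)OC | starting material
2 | hexanoyl chloride | CCCCCC(=O)Cl | starting material
3 | dimethyl 2-hexanoyl-3-oxopentanedioate | CCCCCC(=O)C(C(=O)OC)C(=O)CC(=O)OC | intermediate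
4 | methyl 4-hydroxy-2-oxo-6-pentyl-2H-pyran-5-carboxylate | CCCCCC1=C(C(=O)OC)C(O)=CC(=O)O1 | intermediate
5 | methyl 4-methoxy-2-oxo-6-pentyl-2H-pyran-5-carboxylate | CCCCCC1=C(C(=O)OC)C(OC)=CC(=O)O1 | intermediate
6 | 1,1-dimethoxyethene | C=C(OC)OC | starting material
7 | methyl 5,8,8-trimethoxy-3-oxo-1-pentyl-2-oxabicyclo[2.2.2]oct-5-ene-6-carboxylate (racemic) | CCCCCC12CC(OC)(OC)C(C(=O)O1)C(OC)=C2C(=O)OC | intermediate
8 | methyl 4,4,6-trimethoxy-2-pentylcyclohexa-1,5-diene-1-carboxylate | CCCCCC1=C(C(=O)OC)C(OC)=CC(OC)(OC)C1 | intermediate
9 | methyl 2,4-dimethoxy-6-pentylbenzoate | CCCCCc1cc(OC)cc(OC)c1C(=O)OC | intermediate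
10 | 2,4-dimethoxy-6-pentylbenzoic acid | CCCCCc1cc(OC)cc(OC)c1C(=O)O | intermediate
11 | 5-heptylresorcinol | CCCCCCCc1cc(O)cc(O)c1 | starting material
12 | 2,4-dihydroxy-6-heptylbenzoic acid | CCCCCCCc1cc(O)cc(O)c1C(=O)O | intermediate
13 | benzyl 2,4-dihydroxy-6-heptylbenzoate | CCCCCCCc1cc(O)cc(O)c1C(=O)OCc1ccccc1 | intermediate
14 | 2,4-dimethoxy-6-pentylbenzoic trifluoroacetic anhydride | CCCCCc1cc(OC)cc(OC)c1C(=O)OC(=O)C(F)(F)F | intermediate
15 | benzyl 4-[(2,4-dimethoxy-6-pentylbenzoyl)oxy]-6-heptyl-2-hydroxybenzoate | CCCCCCCc1cc(OC(=O)c2c(CCCCC)cc(OC)cc2OC)cc(O)c1C(=O)OCc1ccccc1 | intermediate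
16 | benzyl 4-[(2,4-dimethoxy-6-pentylbenzoyl)oxy]-6-heptyl-2-methoxybenzoate | CCCCCCCc1cc(OC(=O)c2c(CCCCC)cc(OC)cc2OC)cc(OC)c1C(=O)OCc1ccccc1 | intermediate
17 | 4-[(2,4-dimethoxy-6-pentylbenzoyl)oxy]-6-heptyl-2-methoxybenzoic acid | CCCCCCCc1cc(OC(=O)c2c(CCCCC)cc(OC)cc2OC)cc(OC)c1C(=O)O | target

**Totals**
Total step count: 10.
Longest linear sequence: 8 (steps 1–5 and 8–10). Steps 6 and 7 form the two-step ring A branch.

**Steps most likely to fail**

1. Step 4.
- What may go wrong: the addition may be too slow, because the 4-methoxy group feeds electron density into the diene and C6 is fully substituted. Thermal decay and oligomerisation of the ketene acetal could then outrun the cycloaddition.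
- Change of approach: the fallback raises the electron demand of the diene with a removable halogen instead of forcing the conditions.
- It sets out from 5. Ionic bromination of the only free ring position, C3 (NBS, MeCN, rt, in the dark), should give methyl 3-bromo-4-methoxy-2-oxo-6-pentyl-2H-pyran-5-carboxylate F1. This belongs to the 3-bromo-2-pyrone-5-carboxylate family, which is known to take up electron-rich alkenes under milder heating.
- With 6 in toluene the same two ring bonds would form. The path should run through methyl 4-bromo-5,8,8-trimethoxy-3-oxo-1-pentyl-2-oxabicyclo[2.2.2]oct-5-ene-6-carboxylate F2. After loss of CO2 it should pass through methyl 5-bromo-4,4,6-trimethoxy-2-pentylcyclohexa-1,5-diene-1-carboxylate F3, which should lose methanol to methyl 3-bromo-2,4-dimethoxy-6-pentylbenzoate F4.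
- Hydrogenolysis of the C–Br bond (H2, 10% Pd/C, NaOAc, MeOH) comes back to the route at 9.

2. Step 6.
- What may go wrong: carboxylation between the two hydroxyl groups may compete with the wanted position, the equilibrium may stop short of full conversion, and the product may decarboxylate during the acidic work-up.
- Change of approach: the fallback brings in the carbon at the aldehyde level by electrophilic substitution and oxidises afterwards.
- It sets out from 11. Vilsmeier–Haack formylation (POCl3, DMF, 0 °C to rt, then aqueous hydrolysis) should give 2,4-dihydroxy-6-heptylbenzaldehyde F5. Attack para to one hydroxyl and ortho to the other is the established outcome for 5-alkylresorcinols.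
- Pinnick oxidation (NaClO2, NaH2PO4, DMSO–H2O, with DMSO acting as the hypochlorite scavenger that protects the ring from chlorination) comes back to the route at 12.

3. Step 9.
- What may go wrong: alkylation of the hydrogen-bonded hydroxyl may be slow, and during a long exposure to base the depside ester may be cleaved or its acyl group transferred.
- Change of approach: the fallback changes the order of events so that the methyl ether is in place before the depside bond exists.
- It sets out from 13. Selective alkylation of the free, unchelated O-4 (allyl bromide, 1 equiv, K2CO3, acetone, reflux) should give benzyl 4-(allyloxy)-6-heptyl-2-hydroxybenzoate F6.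
- This compound tolerates forcing methylation (MeI, K2CO3, DMF, 50 °C) to benzyl 4-(allyloxy)-6-heptyl-2-methoxybenzoate F7.
- Tsuji–Trost-type deallylation (Pd(PPh3)4 cat., morpholine, THF, rt) should free benzyl 6-heptyl-4-hydroxy-2-methoxybenzoate F8 without touching the benzyl ester.
- Esterification of F8 with 10 by way of 14 ((CF3CO)2O, toluene, rt) comes back to the route at 16.

**Further compounds**
F1 | step 4 | methyl 3-bromo-4-methoxy-2-oxo-6-pentyl-2H-pyran-5-carboxylate | CCCCCC1=C(C(=O)OC)C(OC)=C(Br)C(=O)O1
F2 | step 4 | methyl 4-bromo-5,8,8-trimethoxy-3-oxo-1-pentyl-2-oxabicyclo[2.2.2]oct-5-ene-6-carboxylate (racemic) | CCCCCC12CC(OC)(OC)C(Br)(C(=O)O1)C(OC)=C2C(=O)OC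
F3 | step 4 | methyl 5-bromo-4,4,6-trimethoxy-2-pentylcyclohexa-1,5-diene-1-carboxylate | CCCCCC1=C(C(=O)OC)C(OC)=C(Br)C(OC)(OC)C1
F4 | step 4 | methyl 3-bromo-2,4-dimethoxy-6-pentylbenzoate | CCCCCc1cc(OC)c(Br)c(OC)c1C(=O)OC
F5 | step 6 | 2,4-dihydroxy-6-heptylbenzaldehyde | CCCCCCCc1cc(O)cc(O)c1C=O
F6 | step 9 | benzyl 4-(allyloxy)-6-heptyl-2-hydroxybenzoate | CCCCCCCc1cc(OCC=C)cc(O)c1C(=O)OCc1ccccc1
F7 | step 9 | benzyl 4-(allyloxy)-6-heptyl-2-methoxybenzoate | CCCCCCCc1cc(OCC=C)cc(OC)c1C(=O)OCc1ccccc1
F8 | step 9 | benzyl 6-heptyl-4-hydroxy-2-methoxybenzoate | CCCCCCCc1cc(O)cc(OC)c1C(=O)OCc1ccccc1
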